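Ring B (C5–C10) is closed between C7 and C8 by ring-closing olefin metathesis. The disconnection exploits the trans-diaxial pair of the C7 isopropenyl and C8 hydroxyl groups next to the C9 oxygen. This pattern is the signature of Fürst–Plattner opening of a 7α,8α-epoxide, hence of a C7=C8 olefin whose allylic C9 carbinol directs the epoxidation. The precursor is a ring A cyclohexane, made from (S)-carvone, that carries a C5 allyl group and a C10 1-hydroxyallyl arm trans to each other. In one operation the metathesis gives the trans-fused octalin with the C7=C8 bond placed between the C6 methylene and the C9 carbinol.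

Key step: step 7

Remark: eremophilane numbering is used for ring positions (ring A = C1–C5 and C10, ring B = C5–C10, methyl groups on C4 and C5, isopropenyl on C7), β is the face of the C5 methyl group, and (2E)-3-methylpent-2-enoic acid is assumed to be purchased as the pure E isomer.

Step 1
Reactants: 1 (S)-(+)-carvone
Product: 4 (S)-5-acetoxy-2-methylcyclohex-2-en-1-one, via methoxy hydroperoxide 2 (not isolated), via peroxyacetate 3 (not isolated)
Conditions: O3, CH2Cl2/MeOH, −78 °C; then Ac2O, Et3N, DMAP (cat.), −78 °C → rt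
Reagents that add atoms: ozone, [O-][O+]=O; methanol, CO
Why: Ozonolysis cleaves only the electron-rich isopropenyl alkene, methanol traps the carbonyl oxide as 2, and acetylation to 3 triggers a Criegee rearrangement in which the ring carbon migrates to oxygen with retention, so the (S) centre of carvone becomes the (S) carbinol centre (future C2) and the acetyl group of 4 is the former isopropenyl C–CH3 unit.

Step 2
Reactants: 4 (S)-5-acetoxy-2-methylcyclohex-2-en-1-one
Product: 5 (5S)-5-hydroxy-2-methylcyclohex-2-en-1-one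
Conditions: K2CO3 (0.2 equiv), MeOH, 0 °C
Reagents that add atoms: none
Why: Base-catalysed transesterification with methanol at low temperature should remove the acetate faster than E1cB loss of acetate from the β-acyloxy ketone, and it does not touch the stereocentre.

Step 3
Reactants: 5 (5S)-5-hydroxy-2-methylcyclohex-2-en-1-one
Product: 6 (5S)-5-[(tert-butyldimethylsilyl)oxy]-2-methylcyclohex-2-en-1-one
Conditions: TBSCl, imidazole, DMF, 0 °C → rt
Reagents that add atoms: tert-butyldimethylsilyl chloride, CC(C)(C)[Si](C)(C)Cl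
Why: Imidazole-promoted silylation of the secondary alcohol gives a base-stable ether that also serves as the steric control element on ring A.

Step 4
Reactants: 6 (5S)-5-[(tert-butyldimethylsilyl)oxy]-2-methylcyclohex-2-en-1-one
Product: 8 (2R,3S,5S)-5-[(tert-butyldimethylsilyl)oxy]-2,3-dimethyl-2-(prop-2-en-1-yl)cyclohexan-1-one, via lithium enolate 7 (not isolated)
Conditions: Me2CuLi (from MeLi and CuI), Et2O, −78 → −30 °C; then allyl bromide, HMPA, THF, −30 °C → rt
Reagents that add atoms: lithium dimethylcuprate, [Li+].C[Cu-]C; allyl bromide, C=CCBr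
Why: In this tandem Gilman conjugate addition–enolate alkylation, methyl adds to C4 anti to the C2 silyloxy group (the 3,5-trans rule of 5-substituted cyclohexenones) and the regiodefined enolate 7 is C-allylated at C5 anti to the new pseudoaxial C4 methyl group, which makes the C4 and C5 methyl groups cis and sets the quaternary centre.

Step 5
Reactants: 8 (2R,3S,5S)-5-[(tert-butyldimethylsilyl)oxy]-2,3-dimethyl-2-(prop-2-en-1-yl)cyclohexan-1-one
Product: 10 (1R,2R,3S,5S)-5-[(tert-butyldimethylsilyl)oxy]-2,3-dimethyl-2-(prop-2-en-1-yl)cyclohexane-1-carbaldehyde, via enol ether 9 (not isolated)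
Conditions: Ph3P(Cl)CH2OMe, KN(SiMe3)2, THF, 0 °C → rt; then Cl3CCO2H, CH2Cl2/H2O, 0 °C; then K2CO3, MeOH, rt
Reagents that add atoms: (methoxymethyl)triphenylphosphonium chloride, COC[P+](c1ccccc1)(c1ccccc1)c1ccccc1.[Cl-]; water, O
Why: Wittig methoxymethylenation gives enol ether 9, acid hydrolysis releases the C9 aldehyde, and base equilibration should place the formyl group equatorial (C10–H α, trans to the C5 methyl) because the axial epimer suffers a syn-diaxial clash with the axial C2 silyloxy group.

Step 6
Reactants: 10 (1R,2R,3S,5S)-5-[(tert-butyldimethylsilyl)oxy]-2,3-dimethyl-2-(prop-2-en-1-yl)cyclohexane-1-carbaldehyde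
Product: 11 (1R)-1-[(1R,2R,3S,5S)-5-[(tert-butyldimethylsilyl)oxy]-2,3-dimethyl-2-(prop-2-en-1-yl)cyclohexyl]prop-2-en-1-ol
Conditions: CH2=CHMgBr, THF, −78 °C; aq. NH4Cl
Reagents that add atoms: vinylmagnesium bromide, C=C[Mg]Br
Why: Grignard 1,2-addition under Felkin–Anh control, with the quaternary C5 as the large group antiperiplanar to the incoming vinyl and attack past the C10 hydrogen, should give the (R)-carbinol that corresponds to the 9α-oxygen of the target.

Step 7
Reactants: 11 (1R)-1-[(1R,2R,3S,5S)-5-[(tert-butyldimethylsilyl)oxy]-2,3-dimethyl-2-(prop-2-en-1-yl)cyclohexyl]prop-2-en-1-ol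
Product: 12 (1R,4aR,5S,7S,8aR)-7-[(tert-butyldimethylsilyl)oxy]-4a,5-dimethyl-1,4,4a,5,6,7,8,8a-octahydronaphthalen-1-ol
Conditions: (H2IMes)(PCy3)Cl2Ru=CHPh (second-generation Grubbs catalyst, 5 mol %), CH2Cl2 (5 mM), 40 °C
Reagents that add atoms: none
Why: The ruthenium benzylidene should initiate at the unhindered allyl terminus on C5, and the new alkylidene closes onto the vinyl carbinol through a ruthenacyclobutane (Chauvin [2+2]/cycloreversion) with loss of ethylene; the closest known reaction type is ring-closing olefin metathesis of 1,7-dienes that carry a free allylic alcohol. Ring B is closed as a six-membered carbocycle by metathesis between C7 and C8, the only cyclisation mode open to this diene. No stereocentre is created: the step turns C7 and C8 into a ring olefin lying between the C6 methylene and the C9 carbinol, which is the array needed to set C8 and C7 afterwards by hydroxyl-directed epoxidation and trans-diaxial opening. The step needs ring closure to win over cross-metathesis oligomerisation and over ruthenium hydride isomerisation of the allylic alcohol; the two arms are trans-diequatorial (gauche) on the chair of ring A, which holds the alkene termini close and makes the trans-fused octalin strain-free, and high dilution with a short reaction time should secure the rest.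

Step 8
Reactants: 12 (1R,4aR,5S,7S,8aR)-7-[(tert-butyldimethylsilyl)oxy]-4a,5-dimethyl-1,4,4a,5,6,7,8,8a-octahydronaphthalen-1-ol
Product: 13 2α-[(tert-butyldimethylsilyl)oxy]-7α,8α-epoxy-4β,5β-dimethyl-10αH-decalin-9α-ol
Conditions: mCPBA, NaHCO3, CH2Cl2, 0 °C
Reagents that add atoms: mCPBA (3-chloroperoxybenzoic acid), OOC(=O)c1cccc(Cl)c1
Why: Peracid epoxidation directed by hydrogen bonding to the pseudoequatorial allylic 9α-hydroxyl (Henbest rule), reinforced by shielding of the β face by the axial C5 methyl group, should give the 7α,8α-epoxide and thereby fix the C8 oxygen configuration.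

Step 9
Reactants: 13 2α-[(tert-butyldimethylsilyl)oxy]-7α,8α-epoxy-4β,5β-dimethyl-10αH-decalin-9α-ol
Product: 14 2α-[(tert-butyldimethylsilyl)oxy]-10αH-eremophil-11-ene-8α,9α-diol
Conditions: CH2=C(CH3)MgBr (4 equiv), CuI (20 mol %), THF, −30 °C → rt; aq. NH4Cl
Reagents that add atoms: isopropenylmagnesium bromide, C=C(C)[Mg]Br
Why: Copper-catalysed Grignard opening of the epoxide should follow the Fürst–Plattner rule, since only attack at C7 from the β face passes through a chair-like transition state to the trans-diaxial product (the course taken by 2α,3α-epoxides of 5α-steroids next to the angular methyl group), which installs the 7β-isopropenyl group with inversion and leaves the 8α-hydroxyl.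

Step 10
Reactants: 14 2α-[(tert-butyldimethylsilyl)oxy]-10αH-eremophil-11-ene-8α,9α-diol; 15 (2E)-3-methylpent-2-enoic acid
Product: 16 2α-[(tert-butyldimethylsilyl)oxy]-8α-hydroxy-10αH-eremophil-11-en-9α-yl (2E)-3-methylpent-2-enoate
Conditions: DCC, DMAP (cat.), CH2Cl2, 0 °C
Reagents that add atoms: none
Why: Steglich esterification with one equivalent of acid should acylate the equatorial 9α-hydroxyl in preference to the axial 8α-hydroxyl, which is flanked by the axial isopropenyl group and two syn-axial hydrogens, and the equatorial ester is also the thermodynamically preferred regioisomer if acyl migration occurs.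

Step 11
Reactants: 16 2α-[(tert-butyldimethylsilyl)oxy]-8α-hydroxy-10αH-eremophil-11-en-9α-yl (2E)-3-methylpent-2-enoate
Product: 17 2α,8α-dihydroxy-10αH-eremophil-11-en-9α-yl (2E)-3-methylpent-2-enoate
Conditions: HF·pyridine, THF/pyridine, 0 °C → rt
Reagents that add atoms: none
Why: Fluoride-mediated desilylation under buffered acidic conditions should free the axial 2α-hydroxyl without ester hydrolysis or acyl migration.

Compound list
1 | (S)-(+)-carvone, (5S)-2-methyl-5-(prop-1-en-2-yl)cyclohex-2-en-1-one | CC1=CC[C@H](C(C)=C)CC1=O | starting material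
2 | (5S)-5-(1-hydroperoxy-1-methoxyethyl)-2-methylcyclohex-2-en-1-one (epimers at the peroxyketal carbon) | CC1=CC[C@H](C(C)(OC)OO)CC1=O | intermediate
3 | 1-methoxy-1-[(1S)-4-methyl-5-oxocyclohex-3-en-1-yl]ethyl ethaneperoxoate (peroxyacetate of 2) | CC1=CC[C@H](C(C)(OC)OOC(C)=O)CC1=O | intermediate
4 | (S)-5-acetoxy-2-methylcyclohex-2-en-1-one, (1S)-4-methyl-5-oxocyclohex-3-en-1-yl acetate | CC1=CC[C@H](OC(C)=O)CC1=O | intermediate
5 | (5S)-5-hydroxy-2-methylcyclohex-2-en-1-one | CC1=CC[C@H](O)CC1=O | intermediate
6 | (5S)-5-[(tert-butyldimethylsilyl)oxy]-2-methylcyclohex-2-en-1-one | CC1=CC[C@H](O[Si](C)(C)C(C)(C)C)CC1=O | intermediate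
7 | lithium (3S,5S)-5-[(tert-butyldimethylsilyl)oxy]-2,3-dimethylcyclohex-1-en-1-olate | [Li]OC1=C(C)[C@@H](C)C[C@H](O[Si](C)(C)C(C)(C)C)C1 | intermediate
8 | (2R,3S,5S)-5-[(tert-butyldimethylsilyl)oxy]-2,3-dimethyl-2-(prop-2-en-1-yl)cyclohexan-1-one | C=CC[C@]1(C)[C@@H](C)C[C@H](O[Si](C)(C)C(C)(C)C)CC1=O | intermediate
9 | tert-butyl{[(1S,3S,4R)-5-(methoxymethylidene)-3,4-dimethyl-4-(prop-2-en-1-yl)cyclohexyl]oxy}dimethylsilane (E/Z mixture) | C=CC[C@]1(C)[C@@H](C)C[C@H](O[Si](C)(C)C(C)(C)C)CC1=COC | intermediate
10 | (1R,2R,3S,5S)-5-[(tert-butyldimethylsilyl)oxy]-2,3-dimethyl-2-(prop-2-en-1-yl)cyclohexane-1-carbaldehyde | C=CC[C@]1(C)[C@@H](C)C[C@H](O[Si](C)(C)C(C)(C)C)C[C@H]1C=O | intermediate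
11 | (1R)-1-[(1R,2R,3S,5S)-5-[(tert-butyldimethylsilyl)oxy]-2,3-dimethyl-2-(prop-2-en-1-yl)cyclohexyl]prop-2-en-1-ol | C=CC[C@]1(C)[C@@H](C)C[C@H](O[Si](C)(C)C(C)(C)C)C[C@H]1[C@H](O)C=C | intermediate
12 | (1R,4aR,5S,7S,8aR)-7-[(tert-butyldimethylsilyl)oxy]-4a,5-dimethyl-1,4,4a,5,6,7,8,8a-octahydronaphthalen-1-ol | C1=CC[C@]2(C)[C@@H](C)C[C@H](O[Si](C)(C)C(C)(C)C)C[C@H]2[C@@H]1O | intermediate
13 | 2α-[(tert-butyldimethylsilyl)oxy]-7α,8α-epoxy-4β,5β-dimethyl-10αH-decalin-9α-ol (epoxide cis to the 9-hydroxyl, trans to the C5 methyl) | O1[C@@H]2C[C@]3(C)[C@@H](C)C[C@H](O[Si](C)(C)C(C)(C)C)C[C@H]3[C@H](O)[C@H]12 | intermediate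
14 | 2α-[(tert-butyldimethylsilyl)oxy]-10αH-eremophil-11-ene-8α,9α-diol | C=C(C)[C@H]1C[C@]2(C)[C@@H](C)C[C@H](O[Si](C)(C)C(C)(C)C)C[C@H]2[C@H](O)[C@@H]1O | intermediate
15 | (2E)-3-methylpent-2-enoic acid | CC/C(C)=C/C(=O)O | starting material
16 | 2α-[(tert-butyldimethylsilyl)oxy]-8α-hydroxy-10αH-eremophil-11-en-9α-yl (2E)-3-methylpent-2-enoate | C=C(C)[C@H]1C[C@]2(C)[C@@H](C)C[C@H](O[Si](C)(C)C(C)(C)C)C[C@H]2[C@H](OC(=O)/C=C(\C)CC)[C@@H]1O | intermediate
17 | 2α,8α-dihydroxy-10αH-eremophil-11-en-9α-yl (2E)-3-methylpent-2-enoate, (2S,4S,5R,7R,8R,9S,10R) | C=C(C)[C@H]1C[C@]2(C)[C@@H](C)C[C@H](O)C[C@H]2[C@H](OC(=O)/C=C(\C)CC)[C@@H]1O | target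

Total step count: 11. Longest linear sequence: 11 steps (from 1; acid 15 is purchased).

Steps most likely to fail:

Step 9. The nucleophile must attack C7 on the face that carries the syn-axial C5 methyl group. The opening may therefore stall, or bromide from the Grignard reagent may open the epoxide in its place. The fallback sets out from 13. The smaller sp-hybridised nucleophile LiC≡CH·H2NCH2CH2NH2 in DMSO should open the epoxide in the same trans-diaxial sense to give 2α-[(tert-butyldimethylsilyl)oxy]-7β-ethynyl-4β,5β-dimethyl-10αH-decalin-8α,9α-diol F1. Zirconium-catalysed methylalumination of the alkyne (Me3Al in excess, Cp2ZrCl2 cat., CH2Cl2, rt; syn addition, methyl to the internal carbon) then gives the alkenylalane F2, which is protonolysed in the flask with water. This returns to the route at diol 14.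

Step 5. The ylide is a strong base, and enolisation of the hindered ketone toward C1 may end in E1cB loss of the axial β-silyloxy group rather than olefination. The fallback sets out from 8. Non-basic methylenation with Cp2TiMe2 (toluene, 65 °C) gives the exocyclic alkene F3. mCPBA should epoxidise this 1,1-disubstituted alkene faster than the monosubstituted allyl alkene, giving the spiro-epoxide F4. Meinwald rearrangement with BF3·OEt2 (CH2Cl2, −78 °C; hydride shift to the tertiary cation) and the same K2CO3/MeOH equilibration return to the route at aldehyde 10.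

Step 10. Discrimination between the two secondary hydroxyls may be insufficient, or the acyl group may migrate to O8 under DMAP, either of which would erode regioselectivity. The fallback sets out from 14. Bu2SnO (toluene, reflux, removal of water) gives the 8,9-O-dibutylstannylene acetal F5, in which the equatorial oxygen on C9 is the more nucleophilic one. Acylation with (2E)-3-methylpent-2-enoyl chloride F6 (from 15 with oxalyl chloride and catalytic DMF) at 0 °C without amine base returns to the route at 16.

Further compounds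
F1 | step 9 | 2α-[(tert-butyldimethylsilyl)oxy]-7β-ethynyl-4β,5β-dimethyl-10αH-decalin-8α,9α-diol | C#C[C@H]1C[C@]2(C)[C@@H](C)C[C@H](O[Si](C)(C)C(C)(C)C)C[C@H]2[C@H](O)[C@@H]1O
F2 | step 9 | (E)-alkenyldimethylalane of F1 with both hydroxyls as dimethylaluminium alkoxides (not isolated) | C[Al](C)/C=C(\C)[C@H]1C[C@]2(C)[C@@H](C)C[C@H](O[Si](C)(C)C(C)(C)C)C[C@H]2[C@H](O[Al](C)C)[C@@H]1O[Al](C)C
F3 | step 5 | tert-butyl{[(1S,3S,4R)-3,4-dimethyl-5-methylidene-4-(prop-2-en-1-yl)cyclohexyl]oxy}dimethylsilane | C=CC[C@]1(C)[C@@H](C)C[C@H](O[Si](C)(C)C(C)(C)C)CC1=C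
F4 | step 5 | spiro-epoxide of F3 at the exocyclic alkene (either epimer at the spiro carbon serves) | C=CC[C@]1(C)[C@@H](C)C[C@H](O[Si](C)(C)C(C)(C)C)CC12CO2
F5 | step 10 | 8,9-O-dibutylstannylene acetal of 14 | C=C(C)[C@H]1C[C@]2(C)[C@@H](C)C[C@H](O[Si](C)(C)C(C)(C)C)C[C@H]2[C@@H]3O[Sn](CCCC)(CCCC)O[C@H]13
F6 | step 10 | (2E)-3-methylpent-2-enoyl chloride | CC/C(C)=C/C(Cl)=O
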